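**Retrosynthetic overview**

1. Structural feature used: ring A of the upper 3-deoxyflavan unit is a phloroglucinol (oxygens on C5, C7, C8a) with a single carbon substituent, C4, on C4a between the two equivalent oxygenated carbons C5 and C8a. Ring A can therefore be grown on a C4-bound alkyne, and either ortho oxygen can later become O1.
2. Target 37 ⇐ hydrogenolysis of 36 ⇐ ring C by O1–C2 Mitsunobu closure with inversion (from 35) ⇐ ring A by benzannulation of siloxyalkyne 26 with 3-siloxycyclobutenone 29 (bonds C4a–C8a, C5–C6, C8–C8a; product 34).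
3. 26 ⇐ terminal alkyne 23 (acetylide oxidation, O-silylation) ⇐ trans-lactone 19 (lactol, one-carbon homologation) ⇐ γ-keto imide 17 (CBS reduction sets the C2 carbinol) ⇐ Evans alkylation of imide 11 with chloro ketone 15 (sets C4).
4. 11 ⇐ 8-bromo-penta-O-benzylcatechin 4 ⇐ (+)-catechin 1. The catechin rings and ring B are bought; ring A is formed in step 16 and ring C in step 18.

Key step: step 16

Remarks: locants C2, C3, C4, C4a–C8a and rings A, B, C refer to the upper unit of the target and are kept for the open-chain intermediates. PBC = penta-O-benzylcatechin-8-yl = (2R,3S)-3,5,7-tris(benzyloxy)-2-[3,4-bis(benzyloxy)phenyl]chroman-8-yl. Ar = 3,4-bis(benzyloxy)phenyl. R* = the chain Ar–CH(OSiMe2t-Bu)–CH2–CH(PBC)– bonded through its last carbon (C4), with the geometry of 26. Assumption: the ynolate is made by acetylide oxidation and not by ester homologation, so that no carbonyl group sits next to C4 when strong base is present.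

**Step 1**
Reactants: 1 (+)-catechin
Product: 2 5,7,3',4'-tetra-O-benzyl-(+)-catechin
Conditions: BnBr (4.4 equiv), K2CO3, DMF, 0 °C to rt, argon
Reagents that add atoms: benzyl bromide, BrCc1ccccc1
Why: Williamson etherification of the four phenols only, since K2CO3 does not deprotonate the secondary C3 alcohol of catechin; no stereocentre is touched.

**Step 2**
Reactants: 2 5,7,3',4'-tetra-O-benzyl-(+)-catechin
Product: 3 8-bromo-5,7,3',4'-tetra-O-benzylcatechin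
Conditions: NBS (1.0 equiv), CH2Cl2, −78 °C to rt
Reagents that add atoms: N-bromosuccinimide, O=C1CCC(=O)N1Br
Why: electrophilic aromatic bromination, which in benzyl-protected catechins is selective for C8, the more nucleophilic of the two free positions of the phloroglucinol ring.

**Step 3**
Reactants: 3 8-bromo-5,7,3',4'-tetra-O-benzylcatechin
Product: 4 8-bromo-3,5,7,3',4'-penta-O-benzylcatechin
Conditions: NaH, BnBr, Bu4NI (cat.), DMF, 0 °C to rt
Reagents that add atoms: benzyl bromide, BrCc1ccccc1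
Why: Williamson etherification of the secondary alkoxide, which removes the last acidic proton before organolithium chemistry and leaves only groups cleaved by the final hydrogenolysis.

**Step 4**
Reactants: 4 8-bromo-3,5,7,3',4'-penta-O-benzylcatechin; 5 oxirane
Product: 7 2-(PBC)ethanol, via aryllithium 6 (not isolated)
Conditions: t-BuLi (2.0 equiv), THF, −78 °C; oxirane (5 equiv), −78 °C to rt; H2O
Reagents that add atoms: none
Why: bromine–lithium exchange outruns deprotonation at −78 °C, and the hindered aryllithium opens the unsubstituted epoxide to place the two-carbon chain on catechin C8.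

**Step 5**
Reactants: 7 2-(PBC)ethanol
Product: 8 (PBC)acetic acid
Conditions: TEMPO (2,2,6,6-tetramethylpiperidin-1-oxyl, 0.2 equiv), PhI(OAc)2 (2.5 equiv), MeCN/H2O, rt
Reagents that add atoms: water, O
Why: oxoammonium-mediated oxidation of the primary alcohol to the aldehyde and, through its hydrate, to the acid, under chlorine-free conditions that spare benzyl ethers and electron-rich arenes.

**Step 6**
Reactants: 8 (PBC)acetic acid; 9 (R)-4-benzyl-2-oxazolidinone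
Product: 11 (4R)-4-benzyl-3-[(PBC)acetyl]oxazolidin-2-one, via mixed pivalic anhydride 10 (not isolated)
Conditions: t-BuCOCl, Et3N, THF, −20 °C; then 9, LiCl, −20 °C to rt
Reagents that add atoms: none
Why: N-acylation of the oxazolidinone through the mixed anhydride, which reacts at the less hindered arylacetyl carbonyl and avoids an acid chloride and ketene formation.

**Step 7**
Reactants: 12 4-bromo-1,2-bis(benzyloxy)benzene; 13 2-chloro-N-methoxy-N-methylacetamide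
Product: 15 2-chloro-1-[3,4-bis(benzyloxy)phenyl]ethanone, via Grignard reagent 14 (not isolated)
Conditions: Mg, THF, rt to 40 °C; then 13, THF, −20 to 0 °C; aq. HCl
Reagents that add atoms: none
Why: acylation of the arylmagnesium bromide by the Weinreb amide, whose magnesium chelate survives until work-up, so the chloromethyl ketone forms without over-addition or attack at C–Cl.

**Step 8**
Reactants: 11 (4R)-4-benzyl-3-[(PBC)acetyl]oxazolidin-2-one; 15 2-chloro-1-[3,4-bis(benzyloxy)phenyl]ethanone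
Product: 17 (4R)-4-benzyl-3-[(2R)-4-Ar-4-oxo-2-(PBC)butanoyl]oxazolidin-2-one, via sodium enolate 16 (not isolated)
Conditions: NaN(SiMe3)2 (1.05 equiv), THF, −78 °C; then 15 (1.5 equiv), Bu4NI (0.1 equiv), −78 to −30 °C
Reagents that add atoms: none
Why: Evans asymmetric alkylation, in which the chelated (Z)-enolate is attacked by the activated α-halo ketone on the face opposite the benzyl group of the (R)-auxiliary; this sets C4 with the geometry of the target [(2R) in 17], whereas the (S)-auxiliary would give the C4 epimer.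

**Step 9**
Reactants: 17 (4R)-4-benzyl-3-[(2R)-4-Ar-4-oxo-2-(PBC)butanoyl]oxazolidin-2-one
Product: 19 (3R,5R)-5-Ar-3-(PBC)dihydrofuran-2(3H)-one (trans), via hydroxy imide 18 (not isolated)
Conditions: (S)-Me-CBS [(S)-1-methyl-3,3-diphenyltetrahydro-1H,3H-pyrrolo[1,2-c][1,3,2]oxazaborole, C18H20BNO] (0.2 equiv), BH3·SMe2 (1.0 equiv), THF, −20 °C; MeOH; then imidazole (cat.), CH2Cl2, rt
Reagents that add atoms: none
Why: Corey–Bakshi–Shibata reduction of the aryl ketone (aryl as the large group, so the (S)-catalyst should give the (R)-carbinol under reagent control), after which the γ-hydroxy imide lactonises and releases the auxiliary.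

**Step 10**
Reactants: 19 (3R,5R)-5-Ar-3-(PBC)dihydrofuran-2(3H)-one
Product: 20 (3R,5R)-5-Ar-3-(PBC)tetrahydrofuran-2-ol (anomer mixture)
Conditions: i-Bu2AlH (1.1 equiv), CH2Cl2, −78 °C; aq. potassium sodium tartrate (KNaC4H4O6)
Reagents that add atoms: none
Why: partial reduction of the γ-lactone to the lactol at −78 °C, where the aluminium hemiacetal does not collapse and no base is present to touch C4.

**Step 11**
Reactants: 20 (3R,5R)-5-Ar-3-(PBC)tetrahydrofuran-2-ol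
Product: 22 (1R,3S)-1-Ar-3-(PBC)pent-4-yn-1-ol, via hydroxy aldehyde 21 (not isolated)
Conditions: dimethyl (1-diazo-2-oxopropyl)phosphonate (2 equiv), K2CO3 (3 equiv), MeOH/THF, 0 °C to rt
Reagents that add atoms: dimethyl (1-diazo-2-oxopropyl)phosphonate, CC(=O)C(=[N+]=[N-])P(=O)(OC)OC
Why: Seyferth–Gilbert homologation in the Ohira–Bestmann form on the ring-opened lactol, where the aldehyde-derived alkylidene carbene undergoes a 1,2-hydrogen shift faster than O–H insertion; the two ortho oxygens twist the aryl ring out of conjugation with the enolate of 21, which should slow epimerisation at C4.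

**Step 12**
Reactants: 22 (1R,3S)-1-Ar-3-(PBC)pent-4-yn-1-ol
Product: 23 tert-butyl{[(1R,3S)-1-Ar-3-(PBC)pent-4-yn-1-yl]oxy}dimethylsilane
Conditions: TBSCl, imidazole, DMF, rt
Reagents that add atoms: tert-butyldimethylsilyl chloride, CC(C)(C)[Si](C)(C)Cl
Why: standard silylation of the secondary alcohol, so that the alkyne C–H is the only acidic site in the next step.

**Step 13**
Reactants: 23 tert-butyl{[(1R,3S)-1-Ar-3-(PBC)pent-4-yn-1-yl]oxy}dimethylsilane
Product: 26 tert-butyl{[(1R,3S)-1-Ar-3-(PBC)-5-(triisopropylsilyloxy)pent-4-yn-1-yl]oxy}dimethylsilane, via lithium acetylide 24 (not isolated), via lithium ynolate 25 (not isolated)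
Conditions: LiN(SiMe3)2 (2.2 equiv), t-BuOOH (1.1 equiv), THF, −78 to 0 °C; then TIPSOTf (1.3 equiv), −78 °C to rt; Et3N-deactivated silica
Reagents that add atoms: tert-butyl hydroperoxide, CC(C)(C)OO; triisopropylsilyl trifluoromethanesulfonate, CC(C)[Si](C(C)C)(C(C)C)OS(=O)(=O)C(F)(F)F
Why: oxidation of the lithium acetylide by lithium tert-butyl peroxide gives the ynolate, which the bulky silyl triflate traps on oxygen, a known route to 1-siloxyalkynes that leaves the propargylic C4–H untouched.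

**Step 14**
Reactants: 27 3-ethoxycyclobut-2-en-1-one
Product: 28 cyclobutane-1,3-dione
Conditions: 1 M aq. HCl, THF, 0 °C to rt; evaporate
Reagents that add atoms: water, O
Why: acid hydrolysis of the vinylogous ester by addition–elimination at C3; the dione is used at once.

**Step 15**
Reactants: 28 cyclobutane-1,3-dione
Product: 29 3-(triisopropylsilyloxy)cyclobut-2-en-1-one
Conditions: TIPSCl, Et3N, CH2Cl2, 0 °C
Reagents that add atoms: triisopropylsilyl chloride, CC(C)[Si](Cl)(C(C)C)C(C)C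
Why: the strongly acidic dione is O-silylated as its ammonium enolate, and the bulky silyl group gives a hydrolytically robust vinylogous silyl ester.

**Step 16**
Reactants: 26 tert-butyl{[(1R,3S)-1-Ar-3-(PBC)-5-(triisopropylsilyloxy)pent-4-yn-1-yl]oxy}dimethylsilane; 29 3-(triisopropylsilyloxy)cyclobut-2-en-1-one
Product: 34 2-R*-3,5-bis(triisopropylsilyloxy)phenol, via siloxyvinylketene 30 (not isolated), via vinylcyclobutenone 31 (not isolated), via dienylketene 32 (not isolated), via cyclohexadienone 33 (not isolated)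
Conditions: 29 (2 equiv), toluene (0.3 M), 80 °C then 110 °C, sealed tube, argon
Reagents that add atoms: none
Why: Danheiser benzannulation: 29 opens by thermal 4π electrocyclic reaction to siloxyvinylketene 30, which adds [2+2] to the ynol ether so that the ketene carbonyl carbon (future C8a) bonds to the alkyne carbon on C4 (future C4a) and the ketene α-carbon (future C6) bonds to the siloxy carbon (future C5). The 4-vinylcyclobutenone 31 opens (4π) to dienylketene 32, and ring A closes by 6π electrocyclisation between the ketene carbon and the terminal CH2 (C8a–C8) to dienone 33, which tautomerises to the phenol. The closest known reaction type is the thermal annulation of cyclobutenones, 3-siloxy ones included, with trialkylsiloxyalkynes to resorcinol and phloroglucinol silyl ethers. No stereocentre is formed (the sp3 ring carbon of 31 is lost on ring opening), and the neutral thermal conditions should leave C4, the C2 silyl ether and the benzyl ethers untouched. The selectivity needed is the regiochemistry of the ketene–alkyne [2+2], secured by the polarisation of the siloxyalkyne, whose carbon on C4 is the nucleophile and pairs with the electrophilic ketene carbon. The ketene carbonyl ends as the one free phenol (C8a) with silyl ethers on C5 and C7, and since C5 and C8a become equivalent after desilylation it does not matter which ortho oxygen is free.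

**Step 17**
Reactants: 34 2-R*-3,5-bis(triisopropylsilyloxy)phenol
Product: 35 2-[(1S,3R)-3-Ar-3-hydroxy-1-(PBC)propyl]benzene-1,3,5-triol
Conditions: Bu4NF (4 equiv), AcOH (4 equiv), degassed THF, 0 °C to rt
Reagents that add atoms: none
Why: fluoride cleaves the two aryl TIPS ethers and the secondary TBS ether, with acetic acid buffering the phenoxides so that the air-sensitive phloroglucinol is not oxidised.

**Step 18**
Reactants: 35 2-[(1S,3R)-3-Ar-3-hydroxy-1-(PBC)propyl]benzene-1,3,5-triol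
Product: 36 (2S,4S)-2-Ar-4-(PBC)chroman-5,7-diol
Conditions: PPh3 (1.5 equiv), diisopropyl azodicarboxylate (1.5 equiv), THF (0.01 M), 0 °C
Reagents that add atoms: none
Why: intramolecular Mitsunobu etherification in which an ortho phenol (the two are equivalent, the para one cannot reach) displaces the activated C2 oxygen in a 6-exo SN2 process with inversion, turning the (R)-carbinol into the (S)-configured C2 of ring C, cis to the C4 substituent.

**Step 19**
Reactants: 36 (2S,4S)-2-Ar-4-(PBC)chroman-5,7-diol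
Product: 37 target CNP0180676.1
Conditions: H2 (1 atm), Pd(OH)2 on carbon (20 wt%), THF/MeOH, rt
Reagents that add atoms: none
Why: hydrogenolysis of the seven benzyl ethers, under conditions where the benzylic C2–O1 bonds and the C4–H of catechin-type oligomers are known to survive.

**Compound list**

1 | (+)-catechin | Oc1cc(O)c2c(c1)O[C@H](c1ccc(O)c(O)c1)[C@@H](O)C2 | starting material
2 | 5,7,3',4'-tetra-O-benzyl-(+)-catechin | O(Cc9ccccc9)c3cc(OCc9ccccc9)c4c(c3)O[C@H](c6ccc(OCc9ccccc9)c(OCc9ccccc9)c6)[C@@H](O)C4 | intermediate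
3 | 8-bromo-5,7,3',4'-tetra-O-benzylcatechin | Brc3c(OCc9ccccc9)cc(OCc9ccccc9)c4c3O[C@H](c6ccc(OCc9ccccc9)c(OCc9ccccc9)c6)[C@@H](O)C4 | intermediate
4 | 8-bromo-3,5,7,3',4'-penta-O-benzylcatechin | Brc3c(OCc9ccccc9)cc(OCc9ccccc9)c4c3O[C@H](c6ccc(OCc9ccccc9)c(OCc9ccccc9)c6)[C@@H](OCc9ccccc9)C4 | intermediate
5 | oxirane | C1CO1 | starting material
6 | 8-lithio-penta-O-benzylcatechin (aryllithium) | [Li]c3c(OCc9ccccc9)cc(OCc9ccccc9)c4c3O[C@H](c6ccc(OCc9ccccc9)c(OCc9ccccc9)c6)[C@@H](OCc9ccccc9)C4 | intermediate (not isolated)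
7 | 2-(PBC)ethanol | OCCc3c(OCc9ccccc9)cc(OCc9ccccc9)c4c3O[C@H](c6ccc(OCc9ccccc9)c(OCc9ccccc9)c6)[C@@H](OCc9ccccc9)C4 | intermediate
8 | (PBC)acetic acid | OC(=O)Cc3c(OCc9ccccc9)cc(OCc9ccccc9)c4c3O[C@H](c6ccc(OCc9ccccc9)c(OCc9ccccc9)c6)[C@@H](OCc9ccccc9)C4 | intermediate
9 | (R)-4-benzyl-2-oxazolidinone | O=C1OC[C@@H](Cc2ccccc2)N1 | starting material
10 | (PBC)acetic pivalic anhydride | CC(C)(C)C(=O)OC(=O)Cc3c(OCc9ccccc9)cc(OCc9ccccc9)c4c3O[C@H](c6ccc(OCc9ccccc9)c(OCc9ccccc9)c6)[C@@H](OCc9ccccc9)C4 | intermediate (not isolated)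
11 | (4R)-4-benzyl-3-[(PBC)acetyl]oxazolidin-2-one | O=C1OC[C@@H](Cc2ccccc2)N1C(=O)Cc3c(OCc9ccccc9)cc(OCc9ccccc9)c4c3O[C@H](c6ccc(OCc9ccccc9)c(OCc9ccccc9)c6)[C@@H](OCc9ccccc9)C4 | intermediate
12 | 4-bromo-1,2-bis(benzyloxy)benzene | Brc1ccc(OCc2ccccc2)c(OCc2ccccc2)c1 | starting material
13 | 2-chloro-N-methoxy-N-methylacetamide | CON(C)C(=O)CCl | starting material
14 | [3,4-bis(benzyloxy)phenyl]magnesium bromide | Br[Mg]c1ccc(OCc2ccccc2)c(OCc2ccccc2)c1 | intermediate (not isolated)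
15 | 2-chloro-1-[3,4-bis(benzyloxy)phenyl]ethanone | ClCC(=O)c1ccc(OCc2ccccc2)c(OCc2ccccc2)c1 | intermediate
16 | sodium (Z)-enolate of 11 | [Na+].[O-]/C(=C\c3c(OCc9ccccc9)cc(OCc9ccccc9)c4c3O[C@H](c6ccc(OCc9ccccc9)c(OCc9ccccc9)c6)[C@@H](OCc9ccccc9)C4)N1[C@H](Cc2ccccc2)COC1=O | intermediate (not isolated)
17 | (4R)-4-benzyl-3-[(2R)-4-Ar-4-oxo-2-(PBC)butanoyl]oxazolidin-2-one | O=C1OC[C@@H](Cc2ccccc2)N1C(=O)[C@H](CC(=O)c5ccc(OCc9ccccc9)c(OCc9ccccc9)c5)c3c(OCc9ccccc9)cc(OCc9ccccc9)c4c3O[C@H](c6ccc(OCc9ccccc9)c(OCc9ccccc9)c6)[C@@H](OCc9ccccc9)C4 | intermediate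
18 | (4R)-4-benzyl-3-[(2R,4R)-4-Ar-4-hydroxy-2-(PBC)butanoyl]oxazolidin-2-one | O=C1OC[C@@H](Cc2ccccc2)N1C(=O)[C@H](C[C@@H](O)c5ccc(OCc9ccccc9)c(OCc9ccccc9)c5)c3c(OCc9ccccc9)cc(OCc9ccccc9)c4c3O[C@H](c6ccc(OCc9ccccc9)c(OCc9ccccc9)c6)[C@@H](OCc9ccccc9)C4 | intermediate (not isolated)
19 | (3R,5R)-5-Ar-3-(PBC)dihydrofuran-2(3H)-one | O=C1O[C@@H](c5ccc(OCc9ccccc9)c(OCc9ccccc9)c5)C[C@@H]1c3c(OCc9ccccc9)cc(OCc9ccccc9)c4c3O[C@H](c6ccc(OCc9ccccc9)c(OCc9ccccc9)c6)[C@@H](OCc9ccccc9)C4 | intermediate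
20 | (3R,5R)-5-Ar-3-(PBC)tetrahydrofuran-2-ol (anomer mixture) | OC1O[C@@H](c5ccc(OCc9ccccc9)c(OCc9ccccc9)c5)C[C@@H]1c3c(OCc9ccccc9)cc(OCc9ccccc9)c4c3O[C@H](c6ccc(OCc9ccccc9)c(OCc9ccccc9)c6)[C@@H](OCc9ccccc9)C4 | intermediate
21 | (2R,4R)-4-Ar-4-hydroxy-2-(PBC)butanal | O=C[C@H](C[C@@H](O)c5ccc(OCc9ccccc9)c(OCc9ccccc9)c5)c3c(OCc9ccccc9)cc(OCc9ccccc9)c4c3O[C@H](c6ccc(OCc9ccccc9)c(OCc9ccccc9)c6)[C@@H](OCc9ccccc9)C4 | intermediate (not isolated)
22 | (1R,3S)-1-Ar-3-(PBC)pent-4-yn-1-ol | O[C@@H](c5ccc(OCc9ccccc9)c(OCc9ccccc9)c5)C[C@@H](C#C)c3c(OCc9ccccc9)cc(OCc9ccccc9)c4c3O[C@H](c6ccc(OCc9ccccc9)c(OCc9ccccc9)c6)[C@@H](OCc9ccccc9)C4 | intermediate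
23 | tert-butyl{[(1R,3S)-1-Ar-3-(PBC)pent-4-yn-1-yl]oxy}dimethylsilane | CC(C)(C)[Si](C)(C)O[C@@H](c5ccc(OCc9ccccc9)c(OCc9ccccc9)c5)C[C@@H](C#C)c3c(OCc9ccccc9)cc(OCc9ccccc9)c4c3O[C@H](c6ccc(OCc9ccccc9)c(OCc9ccccc9)c6)[C@@H](OCc9ccccc9)C4 | intermediate
24 | lithium acetylide of 23 | CC(C)(C)[Si](C)(C)O[C@@H](c5ccc(OCc9ccccc9)c(OCc9ccccc9)c5)C[C@@H](C#C[Li])c3c(OCc9ccccc9)cc(OCc9ccccc9)c4c3O[C@H](c6ccc(OCc9ccccc9)c(OCc9ccccc9)c6)[C@@H](OCc9ccccc9)C4 | intermediate (not isolated)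
25 | lithium ynolate (O–Li on the alkyne terminus of 23) | CC(C)(C)[Si](C)(C)O[C@@H](c5ccc(OCc9ccccc9)c(OCc9ccccc9)c5)C[C@@H](C#CO[Li])c3c(OCc9ccccc9)cc(OCc9ccccc9)c4c3O[C@H](c6ccc(OCc9ccccc9)c(OCc9ccccc9)c6)[C@@H](OCc9ccccc9)C4 | intermediate (not isolated)
26 | tert-butyl{[(1R,3S)-1-Ar-3-(PBC)-5-(triisopropylsilyloxy)pent-4-yn-1-yl]oxy}dimethylsilane (key-step precursor) | CC(C)(C)[Si](C)(C)O[C@@H](c5ccc(OCc9ccccc9)c(OCc9ccccc9)c5)C[C@@H](C#CO[Si](C(C)C)(C(C)C)C(C)C)c3c(OCc9ccccc9)cc(OCc9ccccc9)c4c3O[C@H](c6ccc(OCc9ccccc9)c(OCc9ccccc9)c6)[C@@H](OCc9ccccc9)C4 | intermediate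
27 | 3-ethoxycyclobut-2-en-1-one | CCOC1=CC(=O)C1 | starting material
28 | cyclobutane-1,3-dione | O=C1CC(=O)C1 | intermediate
29 | 3-(triisopropylsilyloxy)cyclobut-2-en-1-one | O=C1C=C(O[Si](C(C)C)(C(C)C)C(C)C)C1 | intermediate
30 | 3-(triisopropylsilyloxy)buta-1,3-dien-1-one | O=C=CC(=C)O[Si](C(C)C)(C(C)C)C(C)C | intermediate (not isolated)
31 | 2-R*-3-(triisopropylsilyloxy)-4-[1-(triisopropylsilyloxy)ethenyl]cyclobut-2-en-1-one (epimers at ring C4) | CC(C)(C)[Si](C)(C)O[C@@H](c5ccc(OCc9ccccc9)c(OCc9ccccc9)c5)C[C@@H](C1=C(O[Si](C(C)C)(C(C)C)C(C)C)C(C(=C)O[Si](C(C)C)(C(C)C)C(C)C)C1=O)c3c(OCc9ccccc9)cc(OCc9ccccc9)c4c3O[C@H](c6ccc(OCc9ccccc9)c(OCc9ccccc9)c6)[C@@H](OCc9ccccc9)C4 | intermediate (not isolated)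
32 | 2-R*-3,5-bis(triisopropylsilyloxy)hexa-1,3,5-trien-1-one (ketene and siloxyvinyl ends cis across C3=C4) | CC(C)(C)[Si](C)(C)O[C@@H](c5ccc(OCc9ccccc9)c(OCc9ccccc9)c5)C[C@@H](C(=C=O)/C(O[Si](C(C)C)(C(C)C)C(C)C)=C\C(=C)O[Si](C(C)C)(C(C)C)C(C)C)c3c(OCc9ccccc9)cc(OCc9ccccc9)c4c3O[C@H](c6ccc(OCc9ccccc9)c(OCc9ccccc9)c6)[C@@H](OCc9ccccc9)C4 | intermediate (not isolated)
33 | 2-R*-3,5-bis(triisopropylsilyloxy)cyclohexa-2,4-dien-1-one | CC(C)(C)[Si](C)(C)O[C@@H](c5ccc(OCc9ccccc9)c(OCc9ccccc9)c5)C[C@@H](C1=C(O[Si](C(C)C)(C(C)C)C(C)C)C=C(O[Si](C(C)C)(C(C)C)C(C)C)CC1=O)c3c(OCc9ccccc9)cc(OCc9ccccc9)c4c3O[C@H](c6ccc(OCc9ccccc9)c(OCc9ccccc9)c6)[C@@H](OCc9ccccc9)C4 | intermediate (not isolated)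
34 | 2-[(1R,3R)-3-Ar-3-(tert-butyldimethylsilyloxy)-1-(PBC)propyl]-3,5-bis(triisopropylsilyloxy)phenol (key-step product) | CC(C)(C)[Si](C)(C)O[C@@H](c5ccc(OCc9ccccc9)c(OCc9ccccc9)c5)C[C@@H](c1c(O)cc(O[Si](C(C)C)(C(C)C)C(C)C)cc1O[Si](C(C)C)(C(C)C)C(C)C)c3c(OCc9ccccc9)cc(OCc9ccccc9)c4c3O[C@H](c6ccc(OCc9ccccc9)c(OCc9ccccc9)c6)[C@@H](OCc9ccccc9)C4 | intermediate
35 | 2-[(1S,3R)-3-Ar-3-hydroxy-1-(PBC)propyl]benzene-1,3,5-triol | O[C@@H](c5ccc(OCc9ccccc9)c(OCc9ccccc9)c5)C[C@@H](c1c(O)cc(O)cc1O)c3c(OCc9ccccc9)cc(OCc9ccccc9)c4c3O[C@H](c6ccc(OCc9ccccc9)c(OCc9ccccc9)c6)[C@@H](OCc9ccccc9)C4 | intermediate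
36 | (2S,4S)-2-Ar-4-(PBC)chroman-5,7-diol | Oc1cc(O)c2c(c1)O[C@H](c5ccc(OCc9ccccc9)c(OCc9ccccc9)c5)C[C@@H]2c3c(OCc9ccccc9)cc(OCc9ccccc9)c4c3O[C@H](c6ccc(OCc9ccccc9)c(OCc9ccccc9)c6)[C@@H](OCc9ccccc9)C4 | intermediate
37 | CNP0180676.1, (2S,4S)-2-(3,4-dihydroxyphenyl)-4-[(2R,3S)-2-(3,4-dihydroxyphenyl)-3,5,7-trihydroxychroman-8-yl]chroman-5,7-diol | Oc1cc(O)c2c(c1)O[C@H](c1ccc(O)c(O)c1)C[C@@H]2c1c(O)cc(O)c2c1O[C@H](c1ccc(O)c(O)c1)[C@@H](O)C2 | target

**Step count**

Total: 19 steps. Longest linear sequence: 16 steps from (+)-catechin (steps 1–6, 8–13, 16–19); steps 7, 14 and 15 make the two side fragments.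

**Steps most likely to fail**

1. Step 16 (key step). The donor-substituted cyclobutenone 29 opens slowly, so the temperature needed may allow thermal 1,3-silyl migration of siloxyalkyne 26 to a silylketene, and excess vinylketene may acylate the product phenol. The fallback sets out from 26 and rejoins the route at 34; it makes the same siloxyvinylketene 30 at room temperature by photochemical Wolff rearrangement. Butane-2,3-dione would be mono-silylated (TIPSOTf, Et3N, CH2Cl2) to 3-(triisopropylsilyloxy)but-3-en-2-one F1. Its lithium enolate (LiN(SiMe3)2, THF, −78 °C) would be acylated with 2,2,2-trifluoroethyl trifluoroacetate to 1,1,1-trifluoro-5-(triisopropylsilyloxy)hex-5-ene-2,4-dione F2. Deacylative diazo transfer (methanesulfonyl azide, Et3N, MeCN/H2O) should then give 1-diazo-3-(triisopropylsilyloxy)but-3-en-2-one F3. Irradiation of F3 with 26 (about 300 nm, CH2Cl2, rt) should deliver 30 and its [2+2] adduct 31 without heating 26; brief warming to 80 °C would complete 31 → 32 → 33 → 34.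

2. Step 11. Hydroxy aldehyde 21 is an α-aryl aldehyde, so epimerisation at C4 through its enolate in basic methanol may compete with homologation, and ring opening of the lactol may be slow. The fallback sets out from lactone 19 and rejoins the route at lithium acetylide 24 inside step 13, bypassing 20–23. Aminolysis of 19 with MeNH(OMe)·HCl/Me3Al (CH2Cl2, 0 °C) would give (2R,4R)-4-Ar-4-hydroxy-N-methoxy-N-methyl-2-(PBC)butanamide F4. Silylation (TBSCl, imidazole, DMF) would give its TBS ether F5, and i-Bu2AlH (THF, −78 °C) the aldehyde (2R,4R)-4-Ar-4-(tert-butyldimethylsilyloxy)-2-(PBC)butanal F6. F6 would be used at once in a base-free Corey–Fuchs olefination (CBr4, PPh3, Zn, CH2Cl2) to tert-butyl{[(1R,3S)-1-Ar-5,5-dibromo-3-(PBC)pent-4-en-1-yl]oxy}dimethylsilane F7. n-BuLi (2.2 equiv, THF, −78 °C) converts F7 into 24, which is carried on with lithium tert-butyl peroxide and TIPSOTf to 26 as in step 13.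

3. Step 18. The para-benzyloxy group of ring B stabilises a benzylic cation, so ionisation of the alkoxyphosphonium intermediate may erode the C2 configuration or lead to the styrene by elimination. The fallback sets out from 34 and rejoins the route at 36; it sets C2 from C4 at the ketone oxidation level instead of by inversion. Camphorsulfonic acid in MeOH/CH2Cl2 (0 °C) should remove only the alkyl TBS ether and give 2-[(1R,3R)-3-Ar-3-hydroxy-1-(PBC)propyl]-3,5-bis(triisopropylsilyloxy)phenol F8. MnO2 (CH2Cl2, rt) would oxidise the benzylic alcohol to (3R)-1-Ar-3-[2-hydroxy-4,6-bis(triisopropylsilyloxy)phenyl]-3-(PBC)propan-1-one F9, which equilibrates with its cyclic hemiketal on the free C8a phenol. Et3SiH/BF3·OEt2 (CH2Cl2, −78 °C) reduces the derived cyclic oxocarbenium ion; hydride delivery anti to the C4 substituent should give the 2,4-cis flavan (2S,4R)-2-Ar-4-(PBC)-5,7-bis(triisopropylsilyloxy)chroman F10 (same geometry as 36). Bu4NF/AcOH (THF, 0 °C) then gives 36.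

**Further compounds**

F1 | step 16 | 3-(triisopropylsilyloxy)but-3-en-2-one | CC(=O)C(=C)O[Si](C(C)C)(C(C)C)C(C)C
F2 | step 16 | 1,1,1-trifluoro-5-(triisopropylsilyloxy)hex-5-ene-2,4-dione | O=C(CC(=O)C(F)(F)F)C(=C)O[Si](C(C)C)(C(C)C)C(C)C
F3 | step 16 | 1-diazo-3-(triisopropylsilyloxy)but-3-en-2-one | [N-]=[N+]=CC(=O)C(=C)O[Si](C(C)C)(C(C)C)C(C)C
F4 | step 11 | (2R,4R)-4-Ar-4-hydroxy-N-methoxy-N-methyl-2-(PBC)butanamide | CON(C)C(=O)[C@H](C[C@@H](O)c5ccc(OCc9ccccc9)c(OCc9ccccc9)c5)c3c(OCc9ccccc9)cc(OCc9ccccc9)c4c3O[C@H](c6ccc(OCc9ccccc9)c(OCc9ccccc9)c6)[C@@H](OCc9ccccc9)C4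
F5 | step 11 | (2R,4R)-4-Ar-4-(tert-butyldimethylsilyloxy)-N-methoxy-N-methyl-2-(PBC)butanamide | CON(C)C(=O)[C@H](C[C@@H](O[Si](C)(C)C(C)(C)C)c5ccc(OCc9ccccc9)c(OCc9ccccc9)c5)c3c(OCc9ccccc9)cc(OCc9ccccc9)c4c3O[C@H](c6ccc(OCc9ccccc9)c(OCc9ccccc9)c6)[C@@H](OCc9ccccc9)C4
F6 | step 11 | (2R,4R)-4-Ar-4-(tert-butyldimethylsilyloxy)-2-(PBC)butanal | O=C[C@H](C[C@@H](O[Si](C)(C)C(C)(C)C)c5ccc(OCc9ccccc9)c(OCc9ccccc9)c5)c3c(OCc9ccccc9)cc(OCc9ccccc9)c4c3O[C@H](c6ccc(OCc9ccccc9)c(OCc9ccccc9)c6)[C@@H](OCc9ccccc9)C4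
F7 | step 11 | tert-butyl{[(1R,3S)-1-Ar-5,5-dibromo-3-(PBC)pent-4-en-1-yl]oxy}dimethylsilane | BrC(Br)=C[C@H](C[C@@H](O[Si](C)(C)C(C)(C)C)c5ccc(OCc9ccccc9)c(OCc9ccccc9)c5)c3c(OCc9ccccc9)cc(OCc9ccccc9)c4c3O[C@H](c6ccc(OCc9ccccc9)c(OCc9ccccc9)c6)[C@@H](OCc9ccccc9)C4
F8 | step 18 | 2-[(1R,3R)-3-Ar-3-hydroxy-1-(PBC)propyl]-3,5-bis(triisopropylsilyloxy)phenol | O[C@@H](c5ccc(OCc9ccccc9)c(OCc9ccccc9)c5)C[C@@H](c1c(O)cc(O[Si](C(C)C)(C(C)C)C(C)C)cc1O[Si](C(C)C)(C(C)C)C(C)C)c3c(OCc9ccccc9)cc(OCc9ccccc9)c4c3O[C@H](c6ccc(OCc9ccccc9)c(OCc9ccccc9)c6)[C@@H](OCc9ccccc9)C4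
F9 | step 18 | (3R)-1-Ar-3-[2-hydroxy-4,6-bis(triisopropylsilyloxy)phenyl]-3-(PBC)propan-1-one | O=C(c5ccc(OCc9ccccc9)c(OCc9ccccc9)c5)C[C@@H](c1c(O)cc(O[Si](C(C)C)(C(C)C)C(C)C)cc1O[Si](C(C)C)(C(C)C)C(C)C)c3c(OCc9ccccc9)cc(OCc9ccccc9)c4c3O[C@H](c6ccc(OCc9ccccc9)c(OCc9ccccc9)c6)[C@@H](OCc9ccccc9)C4
F10 | step 18 | (2S,4R)-2-Ar-4-(PBC)-5,7-bis(triisopropylsilyloxy)chroman (2,4-cis) | CC(C)[Si](C(C)C)(C(C)C)Oc1cc(O[Si](C(C)C)(C(C)C)C(C)C)c2c(c1)O[C@H](c5ccc(OCc9ccccc9)c(OCc9ccccc9)c5)C[C@@H]2c3c(OCc9ccccc9)cc(OCc9ccccc9)c4c3O[C@H](c6ccc(OCc9ccccc9)c(OCc9ccccc9)c6)[C@@H](OCc9ccccc9)C4
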